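**Strategy.** The route rests on cutting the heptanoid at C5. The flavone 7‑OH oxygen, C7 and C8 of ring A, the benzylic stereocentre C5, C4 and the C3 ketone carbon are the six ring atoms of a 2‑alkoxychroman ketal fused to ring A. One three‑component operation joins an 8‑formyl‑7‑O‑Boc galangin 3,5‑dibenzyl ether, an arylethyl Grignard reagent and a chiral 2‑alkoxy‑4‑phenylbutene. It forms C5–C6, unveils an o‑quinone methide across O7–C7–C8–C5, and closes the dihydropyran by hetero‑Diels–Alder addition, forming C5–C4 and O7–C3 and setting C5. Ketal hydrolysis and hydrogenolysis then give the target.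

Key step: step 11

Numbering: flavone atoms keep their usual locants; heptanoid carbons are counted C1 to C7 from the phenyl end, so the ketone is C3 and the stereocentre C5 (two carbons apart; required configuration R).

Auxiliary: the enantiomer of 12 is chosen by a test reaction to leave open the enol ether face that leads to (R)‑C5; both enantiomers of the alcohol are equally available.

Step 1
Reactants: 1 galangin
Product: 2 7-(allyloxy)-3,5-dihydroxyflavone
Conditions: allyl bromide (1.05 equiv), K2CO3 (1.1 equiv), DMF, 0 °C to rt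
Reagents that add atoms: allyl bromide, C=CCBr
Why: Williamson etherification at the most acidic hydroxyl, since O7–H (conjugated with the C4 carbonyl through ring A) ionises first while O3–H and O5–H are held in hydrogen bonds to C4=O, so one equivalent of weak base and halide should alkylate O7 only.

Step 2
Reactants: 2 7-(allyloxy)-3,5-dihydroxyflavone
Product: 3 7-(allyloxy)-3,5-bis(benzyloxy)flavone
Conditions: BnBr (3 equiv), K2CO3 (4 equiv), KI (10 mol%), DMF, 70 °C
Reagents that add atoms: benzyl bromide, BrCc1ccccc1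
Why: Williamson etherification of both remaining hydroxyls, the excess of base and the heating being needed to break the O5–H to C4=O chelate, while the allyl ether is inert at this temperature.

Step 3
Reactants: 3 7-(allyloxy)-3,5-bis(benzyloxy)flavone
Product: 4 3,5-bis(benzyloxy)-7-hydroxyflavone
Conditions: Pd(PPh3)4 (5 mol%), morpholine (5 equiv), THF, rt
Reagents that add atoms: none
Why: Tsuji–Trost deallylation, in which zerovalent palladium ionises the allyl aryl ether (the 7‑oxide of a flavone is a good leaving group) and morpholine captures the allyl cation equivalent, leaving the benzyl ethers untouched.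

Step 4
Reactants: 4 3,5-bis(benzyloxy)-7-hydroxyflavone
Product: 6 3,5-bis(benzyloxy)-8-formyl-7-hydroxyflavone, via hydroxymethyl phenol 5 (not isolated)
Conditions: MgCl2 (3 equiv), Et3N (6 equiv), paraformaldehyde (10 equiv), MeCN, reflux; then cold 1 M aq. HCl
Reagents that add atoms: paraformaldehyde (formaldehyde), C=O
Why: Casnati–Skattebøl magnesium‑mediated ortho‑formylation, in which the magnesium 7‑phenoxide delivers coordinated formaldehyde only ortho to O7 and a second formaldehyde oxidises the benzylic alkoxide 5 by hydride transfer; of the two ortho sites the less hindered C8 (para to the C5 ether, the usual site of electrophilic attack in 5‑O‑alkyl flavones) should react, and the basic medium spares the acid‑sensitive C5 benzyl ether.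

Step 5
Reactants: 6 3,5-bis(benzyloxy)-8-formyl-7-hydroxyflavone
Product: 7 3,5-bis(benzyloxy)-7-(tert-butoxycarbonyloxy)-8-formylflavone
Conditions: Boc2O (1.3 equiv), iPr2NEt (1.5 equiv), DMAP (5 mol%), CH2Cl2, 0 °C
Reagents that add atoms: di-tert-butyl dicarbonate, CC(C)(C)OC(=O)OC(=O)OC(C)(C)C
Why: DMAP‑catalysed O‑acylation of the acidic 7‑phenol gives the aryl tert‑butyl carbonate under mild conditions that leave the aldehyde alone; the labile carbonate is to be used without delay.

Step 6
Reactants: 8 homovanillyl alcohol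
Product: 9 2-[4-(benzyloxy)-3-methoxyphenyl]ethanol
Conditions: BnBr (1.1 equiv), K2CO3 (1.5 equiv), acetone, reflux
Reagents that add atoms: benzyl bromide, BrCc1ccccc1
Why: Williamson etherification that is chemoselective for the phenol, because carbonate deprotonates the phenol but not the primary alcohol.

Step 7
Reactants: 9 2-[4-(benzyloxy)-3-methoxyphenyl]ethanol
Product: 10 1-(benzyloxy)-4-(2-bromoethyl)-2-methoxybenzene
Conditions: CBr4 (1.3 equiv), PPh3 (1.3 equiv), CH2Cl2, 0 °C to rt
Reagents that add atoms: carbon tetrabromide, BrC(Br)(Br)Br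
Why: Appel bromination of a primary alcohol by SN2 displacement of the alkoxyphosphonium ion under neutral conditions that keep the benzyl ether.

Step 8
Reactants: 10 1-(benzyloxy)-4-(2-bromoethyl)-2-methoxybenzene
Product: 11 2-[4-(benzyloxy)-3-methoxyphenyl]ethylmagnesium bromide (Et2O solution, titrated and used at once)
Conditions: Mg turnings (1.5 equiv), I2 (crystal), Et2O, rt to gentle reflux, slow addition of 10
Reagents that add atoms: magnesium, [Mg]
Why: Grignard reagent formation by insertion of magnesium into a primary C–Br bond; 2‑arylethylmagnesium halides carry no β‑leaving group and the aryl ethers are inert, and slow addition limits Wurtz coupling.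

Step 9
Reactants: 12 trans-2-phenylcyclohexanol, used as whichever enantiomer delivers (R)‑C5 in step 11; 13 3-phenylpropanoyl chloride
Product: 14 trans-2-phenylcyclohexyl 3-phenylpropanoate
Conditions: Et3N (1.5 equiv), DMAP (10 mol%), CH2Cl2, 0 °C to rt
Reagents that add atoms: none
Why: DMAP‑catalysed acylation of a secondary alcohol by an acid chloride, in which the carbinol C–O bond is never broken, so both stereocentres of the auxiliary are retained.

Step 10
Reactants: 14 trans-2-phenylcyclohexyl 3-phenylpropanoate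
Product: 15 4-phenyl-2-(trans-2-phenylcyclohexyloxy)but-1-ene
Conditions: Cp2TiMe2 (2.5 equiv), toluene, 70 °C, dark; filtration through basic alumina
Reagents that add atoms: dimethyltitanocene, C[Ti](C)(C1C=CC=C1)C1C=CC=C1
Why: Petasis methylenation, in which thermally formed Cp2Ti=CH2 adds across the ester carbonyl and the oxatitanacycle cycloreverts to the 1,1‑disubstituted enol ether under non‑acidic, non‑basic conditions that neither move the double bond nor touch the auxiliary.

Step 11
Reactants: 7 3,5-bis(benzyloxy)-7-(tert-butoxycarbonyloxy)-8-formylflavone; 11 2-[4-(benzyloxy)-3-methoxyphenyl]ethylmagnesium bromide; 15 4-phenyl-2-(trans-2-phenylcyclohexyloxy)but-1-ene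
Product: 19 (8R,10R)-3,5-bis(benzyloxy)-10-{2-[4-(benzyloxy)-3-methoxyphenyl]ethyl}-2-phenyl-8-(2-phenylethyl)-8-[(trans-2-phenylcyclohexyl)oxy]-9,10-dihydro-4H,8H-pyrano[2,3-f]chromen-4-one (the 2-alkoxychroman ketal fused at C7–C8 of the flavone; alkoxy cis to arylethyl), via magnesium alkoxide 16 (not isolated), via benzylic carbonate 17 (not isolated), via o-quinone methide 18 (not isolated)
Conditions: 7 (1.0 equiv) and 15 (3 equiv), toluene, −78 °C; 11 (1.05 equiv, Et2O) dropwise; −78 °C 1 h, then to rt over 4 h; aq. NaHCO3; chromatography on Et3N-treated silica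
Reagents that add atoms: none
Why: At −78 °C reagent 11 adds to the formyl group of 7, by far the most electrophilic site beside the donor‑deactivated C4 carbonyl and the hindered carbonate, the alkoxide 16 takes the tert‑butoxycarbonyl group from the neighbouring O7 through a six‑membered transition state to give 17, and on warming the magnesium phenoxide expels tert‑butyl carbonate to unveil the E‑configured o‑quinone methide 18, which 15 intercepts. The closest known reaction type is the Grignard‑triggered conversion of ortho‑(Boc‑oxy) salicylaldehydes into o‑quinone methides with in situ trapping by chiral enol ethers, used here on a flavone‑fused salicylaldehyde and a 1,1‑disubstituted enol ether. The single new ring, the dihydropyran O7–C7–C8–C5–C4–C3, closes by an intermolecular inverse‑electron‑demand hetero‑Diels–Alder (4+2) cycloaddition in which C5–C4 and O7–C3 form in one asynchronous event, the nucleophilic CH2 of 15 bonding to the methide carbon and O7 to the oxygen‑bearing carbon. The ketal carbon C3 is set by the auxiliary, whose 2‑phenyl group lies over one face of the enol ether so that 18 adds to the open face, and C5 follows from that same face through the endo placement of the alkoxy group under the heterodiene and the E geometry of 18, which put the alkoxy and arylethyl groups cis and, with the chosen enantiomer of the auxiliary, should give (R)‑C5. The step needs E geometry, secured by allylic 1,3‑strain that turns the arylethyl group away from the magnesium‑bound O7 towards the substituent‑free ring oxygen O1, endo selectivity, which is the normal preference of enol ethers towards o‑quinone methides, and freedom from a second Grignard addition to 18, secured by a titrated 1.05 equiv of 11 and a threefold excess of 15, the surplus of which is recovered.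

Step 12
Reactants: 19 the flavone-fused 2-alkoxychroman ketal
Product: 20 3,5-bis(benzyloxy)-8-[(5R)-7-(4-benzyloxy-3-methoxyphenyl)-3-oxo-1-phenylheptan-5-yl]-7-hydroxyflavone
Conditions: 0.5 M aq. HCl, THF, rt
Reagents that add atoms: water, O
Why: Acid‑catalysed hydrolysis of a mixed aryl alkyl ketal through the oxocarbenium ion and its hemiketal releases the C3 ketone, the 7‑phenol and the auxiliary alcohol; C5 takes no part and keeps its configuration, and dilute acid at rt should spare the C5 benzyl ether.

Step 13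
Reactants: 20 3,5-bis(benzyloxy)-8-[(5R)-7-(4-benzyloxy-3-methoxyphenyl)-3-oxo-1-phenylheptan-5-yl]-7-hydroxyflavone
Product: 21 8-[(5R)-7-(4-hydroxy-3-methoxyphenyl)-3-oxo-1-phenylheptan-5-yl]-3,5,7-trihydroxy-2-phenyl-4H-chromen-4-one (CNP0164153.1)
Conditions: H2 (1 atm), 10% Pd/C, EtOAc/MeOH, rt
Reagents that add atoms: none
Why: Catalytic hydrogenolysis of the three benzyl aryl ethers, under which the tetrasubstituted C2=C3 bond of the chromone, the dialkyl ketone and the C5 stereocentre should stay untouched.

**Compound list**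

1 | galangin (3,5,7-trihydroxy-2-phenyl-4H-chromen-4-one) | O=c1c(O)c(-c2ccccc2)oc2cc(O)cc(O)c12 | starting material
2 | 7-(allyloxy)-3,5-dihydroxyflavone | O=c1c(O)c(-c2ccccc2)oc2cc(OCC=C)cc(O)c12 | intermediate
3 | 7-(allyloxy)-3,5-bis(benzyloxy)flavone | O=c1c(OCc2ccccc2)c(-c2ccccc2)oc2cc(OCC=C)cc(OCc3ccccc3)c12 | intermediate
4 | 3,5-bis(benzyloxy)-7-hydroxyflavone | O=c1c(OCc2ccccc2)c(-c2ccccc2)oc2cc(O)cc(OCc3ccccc3)c12 | intermediate
5 | 3,5-bis(benzyloxy)-7-hydroxy-8-(hydroxymethyl)flavone (formed as its magnesium salt) | O=c1c(OCc2ccccc2)c(-c2ccccc2)oc2c(CO)c(O)cc(OCc3ccccc3)c12 | intermediate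
6 | 3,5-bis(benzyloxy)-8-formyl-7-hydroxyflavone | O=Cc1c(O)cc(OCc2ccccc2)c2c(=O)c(OCc3ccccc3)c(-c3ccccc3)oc12 | intermediate
7 | 3,5-bis(benzyloxy)-7-(tert-butoxycarbonyloxy)-8-formylflavone | O=Cc1c(OC(=O)OC(C)(C)C)cc(OCc2ccccc2)c2c(=O)c(OCc3ccccc3)c(-c3ccccc3)oc12 | intermediate
8 | homovanillyl alcohol, 2-(4-hydroxy-3-methoxyphenyl)ethanol | COc1cc(CCO)ccc1O | starting material
9 | 2-[4-(benzyloxy)-3-methoxyphenyl]ethanol | COc1cc(CCO)ccc1OCc1ccccc1 | intermediate
10 | 1-(benzyloxy)-4-(2-bromoethyl)-2-methoxybenzene | COc1cc(CCBr)ccc1OCc1ccccc1 | intermediate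
11 | 2-[4-(benzyloxy)-3-methoxyphenyl]ethylmagnesium bromide | COc1cc(CC[Mg]Br)ccc1OCc1ccccc1 | intermediate
12 | trans-2-phenylcyclohexanol (one enantiomer; the auxiliary is drawn without its configuration here and in 14, 15 and 19) | OC1CCCCC1c1ccccc1 | starting material
13 | 3-phenylpropanoyl chloride | O=C(Cl)CCc1ccccc1 | starting material
14 | trans-2-phenylcyclohexyl 3-phenylpropanoate | O=C(CCc1ccccc1)OC1CCCCC1c1ccccc1 | intermediate
15 | 4-phenyl-2-(trans-2-phenylcyclohexyloxy)but-1-ene | C=C(CCc1ccccc1)OC1CCCCC1c1ccccc1 | intermediate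
16 | bromomagnesium alkoxide of 3,5-bis(benzyloxy)-7-(tert-butoxycarbonyloxy)-8-{3-[4-(benzyloxy)-3-methoxyphenyl]-1-hydroxypropyl}flavone (both carbinol epimers) | COc1cc(CCC(O[Mg]Br)c2c(OC(=O)OC(C)(C)C)cc(OCc3ccccc3)c3c(=O)c(OCc4ccccc4)c(-c4ccccc4)oc23)ccc1OCc1ccccc1 | intermediate
17 | bromomagnesium 7-phenoxide of 3,5-bis(benzyloxy)-8-{3-[4-(benzyloxy)-3-methoxyphenyl]-1-(tert-butoxycarbonyloxy)propyl}-7-hydroxyflavone | COc1cc(CCC(OC(=O)OC(C)(C)C)c2c(O[Mg]Br)cc(OCc3ccccc3)c3c(=O)c(OCc4ccccc4)c(-c4ccccc4)oc23)ccc1OCc1ccccc1 | intermediate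
18 | (8E)-3,5-bis(benzyloxy)-8-{3-[4-(benzyloxy)-3-methoxyphenyl]propylidene}-2-phenyl-4H-chromene-4,7(8H)-dione (o-quinone methide) | O=C1C=C(OCc2ccccc2)C2=C(OC(c3ccccc3)=C(OCc3ccccc3)C2=O)/C1=C\CCc1ccc(OCc2ccccc2)c(OC)c1 | intermediate
19 | (8R,10R)-3,5-bis(benzyloxy)-10-{2-[4-(benzyloxy)-3-methoxyphenyl]ethyl}-2-phenyl-8-(2-phenylethyl)-8-[(trans-2-phenylcyclohexyl)oxy]-9,10-dihydro-4H,8H-pyrano[2,3-f]chromen-4-one | O=c1c(OCc2ccccc2)c(-c2ccccc2)oc2c1c(OCc1ccccc1)cc1O[C@](OC3CCCCC3c3ccccc3)(CCc3ccccc3)C[C@@H](CCc3ccc(OCc4ccccc4)c(OC)c3)c12 | intermediate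
20 | 3,5-bis(benzyloxy)-8-[(5R)-7-(4-benzyloxy-3-methoxyphenyl)-3-oxo-1-phenylheptan-5-yl]-7-hydroxyflavone | COc1cc(CC[C@H](CC(=O)CCc2ccccc2)c2c(O)cc(OCc3ccccc3)c3c(=O)c(OCc4ccccc4)c(-c4ccccc4)oc23)ccc1OCc1ccccc1 | intermediate
21 | 8-[(5R)-7-(4-hydroxy-3-methoxyphenyl)-3-oxo-1-phenylheptan-5-yl]-3,5,7-trihydroxy-2-phenyl-4H-chromen-4-one | COc1cc(CC[C@H](CC(=O)CCc2ccccc2)c2c(O)cc(O)c3c(=O)c(O)c(-c4ccccc4)oc23)ccc1O | target

**Step count.** Total: 13 steps. Longest linear sequence: 8 steps (steps 1, 2, 3, 4, 5, 11, 12, 13).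

**Steps most likely to fail**

Step 11. Facial or endo control may erode, or trapping may be slow enough for the quinone methide to dimerise or tautomerise, because the 1,1‑disubstituted enol ether is bulkier than a vinyl ether and may react through another conformation. The fallback sets out from 7, 11 and (1S,2R)-trans-2-phenylcyclohexanol F9 and comes back at 20. Alcohol F9 is vinylated ([Ir(cod)Cl]2, Na2CO3, vinyl acetate, toluene, 100 °C) to (1S,2R)-2-phenylcyclohexyl vinyl ether F1, the monosubstituted enol ether class for which this cascade is established. Aldehyde 7, reagent 11 and F1 under the conditions of step 11 should give the acetal cycloadduct F2. Dilute aqueous HCl in THF opens it to the lactol F3 and returns F9. 2‑Phenylethylmagnesium bromide (3 equiv, THF, 0 °C) adds to the open hydroxy aldehyde form to give the phenol alcohol F4, whose C3 epimers are of no consequence. Dess–Martin periodinane (NaHCO3, CH2Cl2, 0 °C) oxidises the secondary alcohol to ketone 20. C3 thus enters at the aldehyde level and the C2–C3 bond is made afterwards.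

Step 4. Formylation may go to C6 in place of C8, or stall through slow hydroxymethylation of the electron‑poor phenoxide or incomplete hydride transfer. The fallback sets out from 3 and comes back at 6. An aromatic Claisen rearrangement (N,N‑diethylaniline, 190 °C) carries the allyl group from O7 to C8 within the molecule and should give 8-allyl-3,5-bis(benzyloxy)-7-hydroxyflavone F5. RuHCl(CO)(PPh3)3 (5 mol%, toluene, 80 °C) moves the double bond into conjugation to give 3,5-bis(benzyloxy)-7-hydroxy-8-[(E)-prop-1-enyl]flavone F6. Lemieux–Johnson cleavage (OsO4 2 mol%, NaIO4, 2,6‑lutidine, dioxane/H2O) then gives aldehyde 6.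

Step 1. Alkylation may spread to O3 or go twice, since the site selectivity rests only on the acidity difference between the hydroxyls. The fallback sets out from 1 and comes back at 2. Acetic anhydride in pyridine gives galangin triacetate F7. Allyl bromide, K2CO3 and KI in refluxing acetone exchange only the most labile ester, the 7‑acetate, for an allyl group and should give 7-(allyloxy)-3,5-diacetoxyflavone F8. K2CO3 in MeOH at rt removes the two remaining acetates to give 2.

**Further compounds**

F1 | step 11 | (1S,2R)-2-phenylcyclohexyl vinyl ether | C=CO[C@H]1CCCC[C@@H]1c1ccccc1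
F2 | step 11 | (8R,10R)-3,5-bis(benzyloxy)-10-{2-[4-(benzyloxy)-3-methoxyphenyl]ethyl}-2-phenyl-8-{[(1S,2R)-2-phenylcyclohexyl]oxy}-9,10-dihydro-4H,8H-pyrano[2,3-f]chromen-4-one (acetal cycloadduct) | O=c1c(OCc2ccccc2)c(-c2ccccc2)oc2c1c(OCc1ccccc1)cc1O[C@@H](O[C@H]3CCCC[C@@H]3c3ccccc3)C[C@@H](CCc3ccc(OCc4ccccc4)c(OC)c3)c12
F3 | step 11 | (10R)-3,5-bis(benzyloxy)-10-{2-[4-(benzyloxy)-3-methoxyphenyl]ethyl}-8-hydroxy-2-phenyl-9,10-dihydro-4H,8H-pyrano[2,3-f]chromen-4-one (lactol, both anomers) | O=c1c(OCc2ccccc2)c(-c2ccccc2)oc2c1c(OCc1ccccc1)cc1OC(O)C[C@@H](CCc3ccc(OCc4ccccc4)c(OC)c3)c12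
F4 | step 11 | 3,5-bis(benzyloxy)-8-[(5R)-7-(4-benzyloxy-3-methoxyphenyl)-3-hydroxy-1-phenylheptan-5-yl]-7-hydroxyflavone (C3 epimers) | COc1cc(CC[C@H](CC(O)CCc2ccccc2)c2c(O)cc(OCc3ccccc3)c3c(=O)c(OCc4ccccc4)c(-c4ccccc4)oc23)ccc1OCc1ccccc1
F5 | step 4 | 8-allyl-3,5-bis(benzyloxy)-7-hydroxyflavone | O=c1c(OCc2ccccc2)c(-c2ccccc2)oc2c(CC=C)c(O)cc(OCc3ccccc3)c12
F6 | step 4 | 3,5-bis(benzyloxy)-7-hydroxy-8-[(E)-prop-1-enyl]flavone | O=c1c(OCc2ccccc2)c(-c2ccccc2)oc2c(/C=C/C)c(O)cc(OCc3ccccc3)c12
F7 | step 1 | galangin triacetate (3,5,7-triacetoxyflavone) | CC(=O)Oc1cc(OC(C)=O)c2c(=O)c(OC(C)=O)c(-c3ccccc3)oc2c1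
F8 | step 1 | 7-(allyloxy)-3,5-diacetoxyflavone | C=CCOc1cc(OC(C)=O)c2c(=O)c(OC(C)=O)c(-c3ccccc3)oc2c1
F9 | step 11 | (1S,2R)-trans-2-phenylcyclohexanol | O[C@H]1CCCC[C@@H]1c1ccccc1
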